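The target in this flask has all but stopped climbing in the readings, and the person taking over the bench should leave it alone. Monday's run is this very flask, followed up to 240 min.

| setting | Monday's | flask |
|---|---|---|
| substrate | 0.30 M | 0.30 M |
| coupling partner | 0.33 M | 0.330 M |
| temperature | 70 °C | 70 °C |
| remark | the very flask that is asked about, followed so far |  |
| time |  | 6.0 h |

Monday's run (percent of the substrate charged): time / min: target / % = 20.0: 22.9; 50.0: 37.7; 90.0: 45.4; 150: 49.8; 240: 50.4

(readings scatter by 0.3 percentage points)

- birch: at 6.0 h add coupling partner, 100% of the amount charged, then wait 6.0 h
- ash: change nothing and wait 6.0 h more
- elm: at 6.0 h take out 90% of the target then present, then wait 6.0 h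
- larch: at 6.0 h raise the temperature by 20 K, then wait 6.0 h

- a species is counted by the substrate in it: one side product B counts as two
- target that was removed still counts
- the numbers in the tables scatter with a standard deviation of 0.3 percentage points
- what may be going on: substrate + coupling partner -> target; substrate -> side product A; 2 substrate -> side product B
- the earlier runs do not show what temperature does; that part of a forecast is a guess
- additions bring no volume worth counting

* target, in percent of the substrate first charged, at 6.0 h
* the remedy with the largest gain of target, or "none" below 2 percentage points (birch / ash / elm / larch / none)
* target present, with what was taken out counted in, in percent of the substrate first charged, after ash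
* target present, with what was taken out counted in, in percent of the substrate first charged, after larch

We take the last reading as a first plateau and compute the small remainder as a correction. The gaps to that plateau are 28 percentage points at 20.0 min and 5 points at 90.0 min, both far above the scatter.

  time constant = elapsed time / ln(earlier gap / later gap) = 41.1 min

This tail constant is the time in which what is still to come falls by the factor e. It adds a correction to the last reading:

  still to come after 240 min: 0.13 points
  target at 6.0 h: 50.5%
  still to come after 6.0 h: 0.007 points

About half of the substrate became target, so we put the substrate left at 6.0 h near 0.0138%, and we reckon coupling partner at 54.1% of its charge. By this reckoning substrate is the limiting reagent. Even turned wholly into target, that substrate gives less than the 2 points margin, and the readings show no fall of target; what heat does is a guess. So we expect 50.5% now and after ash or larch, and best none.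

The forecast says 50.7%, a little above ours, then 50.8% after ash, 50.8% after larch and best none, since “there is nothing left to convert”.

The flask gives 50.9%, 50.9% after ash, 50.9% after larch and best none. Our figure lies 0.40 points below, near the 0.3 points scatter of its last reading.

    substrate + coupling partner → target (k = 8.40 × 10⁻⁴ /M/s, Ea = 86.0 kJ/mol)
    substrate → side product A (k = 1.90 × 10⁻⁴ /s, Ea = 113 kJ/mol)
    2 substrate → side product B (k = 3.30 × 10⁻⁵ /M/s, Ea = 68.0 kJ/mol)
    (constants at 70 °C)

In this flask birch gains most, 0.032 points, which is below the 2 points margin. An average constant of the same kind, taken for the substrate of this flask from charge to remainder, uses the 0.0469% of substrate left at 6.0 h and gives 47.0 min, longer than our 41.1 min from the target gaps. In the neighbour flask with 0.20 M of coupling partner, 0.234% of substrate stands at 6.0 h, so its constant is 59.4 min, and its target is 36.6%.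

The readings are simulated with made-up constants, and the scatter is random.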